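## Retrosynthetic overview

1. Sophonorol F is a (3S)-3-hydroxyisoflavanone (CIP order at C3: OH > C4 > C2 > aryl). The last operation removes two methoxymethyl ethers, on O5 and O4'.
2. Key disconnection: ring C is opened at O1–C2, together with the C3–OH bond and the C8–prenyl bond. This leads back to an acyclic, achiral 1,2-diarylprop-2-en-1-one whose future O1 carries a 1,1-dimethylallyl group.
3. Enabling feature: on ring A the prenyl group at C8 is ortho to O1 (aromatic Claisen pattern), C2 is the β-carbon of the C4 ketone (oxa-Michael pattern) and C3 is its α-carbon (enolate oxidation). One sigmatropic shift therefore installs the C8 prenyl and unmasks exactly the oxygen that must close the ring, while O5 stays blocked.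
4. The enone is cut at C3–C4 into a ring-A benzaldehyde (from 2,4,6-trihydroxybenzaldehyde) and a ring-B 1-arylvinyllithium (Shapiro reaction, from 2',4'-dihydroxyacetophenone; its 3'-prenyl comes from an earlier chelation-directed Claisen rearrangement).
5. Ring order: rings A and B are bought as arenes; ring C is the only ring made, in the key step.

Key step: step 11

Abbreviations: prenyl = 3-methylbut-2-en-1-yl; MOM = methoxymethyl.

Remark (assumption): the sense of induction of the camphor-derived oxaziridine on the isoflavanone enolate is assumed to follow the trend for 2-substituted 1-tetralone and 3-substituted chroman-4-one enolates. That trend points to the (−)-reagent for the (3S)-alcohol; if the sense is opposite on this enolate, the (+)-reagent is used in the same way.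

## Route

Step 1
Reactants: 1 2,4,6-trihydroxybenzaldehyde
Product: 2 2,6-dihydroxy-4-methoxybenzaldehyde
Conditions: Me2SO4 (1.0 equiv), K2CO3 (1.0 equiv), acetone, 0 °C to rt
Reagents that add atoms: dimethyl sulfate, COS(=O)(=O)OC
Why: Williamson O-methylation with one equivalent of base should pick the 4-OH, the most acidic hydroxyl and the only one not hydrogen-bonded to the formyl group.

Step 2
Reactants: 2 2,6-dihydroxy-4-methoxybenzaldehyde
Product: 3 2-hydroxy-4-methoxy-6-[(2-methylbut-3-en-2-yl)oxy]benzaldehyde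
Conditions: tert-butyl 2-methylbut-3-en-2-yl carbonate (1.2 equiv), Pd(PPh3)4 (2 mol%), THF, 0 °C
Reagents that add atoms: tert-butyl 2-methylbut-3-en-2-yl carbonate, CC(C)(C)OC(=O)OC(C)(C)C=C
Why: Decarboxylative Tsuji–Trost O-allylation, in which the phenoxide attacks the more substituted terminus of the 1,1-dimethylallyl palladium complex under kinetic control, should stop at the mono-ether because the remaining hydroxyl is locked in a hydrogen bond to the formyl group.

Step 3
Reactants: 3 2-hydroxy-4-methoxy-6-[(2-methylbut-3-en-2-yl)oxy]benzaldehyde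
Product: 4 4-methoxy-2-(methoxymethoxy)-6-[(2-methylbut-3-en-2-yl)oxy]benzaldehyde
Conditions: NaH, MOMCl, DMF, 0 °C
Reagents that add atoms: chloromethyl methyl ether, COCCl
Why: Williamson-type alkylation of the sodium phenoxide with the very reactive chloromethyl ether should overcome the chelation of this hydroxyl at a temperature far below that of the Claisen rearrangement of the allyl ether.

Step 4
Reactants: 5 1-(2,4-dihydroxyphenyl)ethanone
Product: 6 1-{2-hydroxy-4-[(2-methylbut-3-en-2-yl)oxy]phenyl}ethanone
Conditions: tert-butyl 2-methylbut-3-en-2-yl carbonate (1.2 equiv), Pd(PPh3)4 (2 mol%), THF, 0 °C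
Reagents that add atoms: tert-butyl 2-methylbut-3-en-2-yl carbonate, CC(C)(C)OC(=O)OC(C)(C)C=C
Why: The same Tsuji–Trost O-allylation should be selective for the 4-OH because the 2-OH is chelated to the acetyl group.

Step 5
Reactants: 6 1-{2-hydroxy-4-[(2-methylbut-3-en-2-yl)oxy]phenyl}ethanone
Product: 8 1-[2,4-dihydroxy-3-(3-methylbut-2-en-1-yl)phenyl]ethanone, via cyclohexadienone 7 (not isolated)
Conditions: PhNEt2, 120 °C
Reagents that add atoms: none
Why: Aromatic Claisen rearrangement followed by enolization should go to C3 rather than C5, because the chelate between the 2-OH and the acetyl group raises the double-bond character of the C3–C4 bond.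

Step 6
Reactants: 8 1-[2,4-dihydroxy-3-(3-methylbut-2-en-1-yl)phenyl]ethanone
Product: 9 1-[2-hydroxy-4-(methoxymethoxy)-3-(3-methylbut-2-en-1-yl)phenyl]ethanone
Conditions: MOMCl (1.1 equiv), K2CO3, acetone, rt
Reagents that add atoms: chloromethyl methyl ether, COCCl
Why: Williamson-type alkylation with a weak base should reach only the free 4-OH, the chelated 2-OH staying untouched.

Step 7
Reactants: 9 1-[2-hydroxy-4-(methoxymethoxy)-3-(3-methylbut-2-en-1-yl)phenyl]ethanone
Product: 10 1-[2-methoxy-4-(methoxymethoxy)-3-(3-methylbut-2-en-1-yl)phenyl]ethanone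
Conditions: MeI, Cs2CO3, DMF, 40 °C
Reagents that add atoms: iodomethane, CI
Why: Williamson O-methylation under forcing polar aprotic conditions should alkylate the chelated phenol, the only acidic site left.

Step 8
Reactants: 10 1-[2-methoxy-4-(methoxymethoxy)-3-(3-methylbut-2-en-1-yl)phenyl]ethanone
Product: 11 N'-{1-[2-methoxy-4-(methoxymethoxy)-3-(3-methylbut-2-en-1-yl)phenyl]ethylidene}-2,4,6-tri(propan-2-yl)benzenesulfonohydrazide
Conditions: 2,4,6-triisopropylbenzenesulfonohydrazide, PPTS (cat.), MeOH–THF, rt
Reagents that add atoms: 2,4,6-triisopropylbenzenesulfonohydrazide, CC(C)c1cc(C(C)C)c(S(=O)(=O)NN)c(C(C)C)c1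
Why: Hydrazone condensation of the methyl ketone should give the Shapiro precursor, the triisopropylphenyl group preventing ortho-lithiation of the sulfonyl arene in the next step.

Step 9
Reactants: 11 the triisopropylbenzenesulfonyl hydrazone of ketone 10; 4 4-methoxy-2-(methoxymethoxy)-6-[(2-methylbut-3-en-2-yl)oxy]benzaldehyde
Product: 13 racemic 1-{4-methoxy-2-(methoxymethoxy)-6-[(2-methylbut-3-en-2-yl)oxy]phenyl}-2-[2-methoxy-4-(methoxymethoxy)-3-(3-methylbut-2-en-1-yl)phenyl]prop-2-en-1-ol, via vinyllithium 12 (not isolated)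
Conditions: n-BuLi (2.1 equiv), THF, −78 to 0 °C; then 4, −78 °C; then H2O
Reagents that add atoms: none
Why: In the Shapiro reaction, double deprotonation of the hydrazone and loss of sulfinate and N2 should give the 1-arylvinyllithium, which adds 1,2 to the non-enolizable aldehyde; the new carbinol centre is racemic and is erased in step 10.

Step 10
Reactants: 13 the racemic diarylpropenol from step 9
Product: 14 1-{4-methoxy-2-(methoxymethoxy)-6-[(2-methylbut-3-en-2-yl)oxy]phenyl}-2-[2-methoxy-4-(methoxymethoxy)-3-(3-methylbut-2-en-1-yl)phenyl]prop-2-en-1-one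
Conditions: (n-Pr4N)RuO4 (5 mol%), NMO (1.5 equiv), 4 Å MS, CH2Cl2, 0 °C to rt
Reagents that add atoms: none
Why: Ley–Griffith oxidation of the benzylic and allylic alcohol runs under neutral conditions and should spare the ionization-prone carbinol, both acetals, the tertiary allyl ether and the alkenes.

Step 11
Reactants: 14 the 1,2-diarylprop-2-en-1-one from step 10
Product: 19 (3S)-3-hydroxy-7-methoxy-5-(methoxymethoxy)-3-[2-methoxy-4-(methoxymethoxy)-3-(3-methylbut-2-en-1-yl)phenyl]-8-(3-methylbut-2-en-1-yl)-2,3-dihydro-4H-chromen-4-one, via Claisen dienone 15 (not isolated), via ortho-prenyl phenol enone 16 (not isolated), via racemic isoflavanone 17 (not isolated), via potassium enolate 18 (not isolated)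
Conditions: degassed PhMe (0.02 M), 105 °C; then THF, KN(SiMe3)2 (1.1 equiv), −78 °C; then (−)-[(8,8-dichlorocamphoryl)sulfonyl]oxaziridine (1.3 equiv), −78 to −45 °C; then AcOH
Reagents that add atoms: (−)-[(8,8-dichlorocamphoryl)sulfonyl]oxaziridine (the enantiomer derived from (1R)-(−)-10-camphorsulfonic acid), CC1(C)[C@H]2CC[C@@]13CS(=O)(=O)N4O[C@]34C2(Cl)Cl
Why: Heating triggers the aromatic Claisen rearrangement ([3,3]-sigmatropic shift) of the ring-A 1,1-dimethylallyl ether to its only free ortho carbon (future C8), and enolization of dienone 15 releases phenol 16, whose free oxygen is by construction the one next to the new prenyl group. This oxygen adds to the methylene terminus of the α-aryl enone (oxa-Michael addition), which forms the O1–C2 bond and closes ring C in the 6-endo-trig mode; material that has not closed thermally closes as its potassium phenoxide, so everything converges on the cyclic enolate 18. Oxygen transfer from the enantiopure N-sulfonyloxaziridine to C3 of 18 (Davis oxidation) then sets the only stereocentre under reagent control, the camphor scaffold differentiating the two faces of the planar, ring-fixed enolate. The closest known reaction types are the Claisen rearrangement of 1,1-dimethylallyl ethers of ortho-acylphenols, the oxa-Michael closure of 2'-hydroxy-α-methylenedeoxybenzoins to isoflavanones, and the oxaziridine hydroxylation of 2-substituted 1-tetralone and 3-substituted chroman-4-one enolates. The step needs regioselectivity (8-prenyl, not 6-prenyl), secured because O5 stays blocked as its MOM ether so that only the oxygen unmasked by the sigmatropic shift can cyclize, and chemoselectivity, secured because the enolate is far more nucleophilic towards the oxaziridine than the trisubstituted alkenes at low temperature. It also needs facial selectivity at C3, which nothing in the achiral substrate provides and which therefore rests on the reagent alone.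

Step 12
Reactants: 19 the (3S)-bis-MOM ether from step 11
Product: 20 sophonorol F, (3S)-3,5-dihydroxy-3-[4-hydroxy-2-methoxy-3-(3-methylbut-2-en-1-yl)phenyl]-7-methoxy-8-(3-methylbut-2-en-1-yl)-2,3-dihydro-4H-chromen-4-one
Conditions: HCl (1.25 M in MeOH), 0 °C to rt
Reagents that add atoms: none
Why: Acid-catalysed transacetalization to methanol should remove both MOM ethers under conditions mild enough that the ortho-prenylphenol does not close to a chroman and the tertiary α-ketol, whose ionization is disfavoured by the adjacent carbonyl, keeps its configuration.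

## Compound list

1 | 2,4,6-trihydroxybenzaldehyde | O=Cc1c(O)cc(O)cc1O | starting material
2 | 2,6-dihydroxy-4-methoxybenzaldehyde | COc1cc(O)c(C=O)c(O)c1 | intermediate
3 | 2-hydroxy-4-methoxy-6-[(2-methylbut-3-en-2-yl)oxy]benzaldehyde | COc1cc(O)c(C=O)c(OC(C)(C)C=C)c1 | intermediate
4 | 4-methoxy-2-(methoxymethoxy)-6-[(2-methylbut-3-en-2-yl)oxy]benzaldehyde | COCOc1cc(OC)cc(OC(C)(C)C=C)c1C=O | intermediate
5 | 1-(2,4-dihydroxyphenyl)ethanone | CC(=O)c1ccc(O)cc1O | starting material
6 | 1-{2-hydroxy-4-[(2-methylbut-3-en-2-yl)oxy]phenyl}ethanone | CC(=O)c1ccc(OC(C)(C)C=C)cc1O | intermediate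
7 | racemic 4-acetyl-3-hydroxy-2-(3-methylbut-2-en-1-yl)cyclohexa-3,5-dien-1-one (not isolated) | CC(=O)C1=C(O)C(CC=C(C)C)C(=O)C=C1 | intermediate
8 | 1-[2,4-dihydroxy-3-(3-methylbut-2-en-1-yl)phenyl]ethanone | CC(=O)c1ccc(O)c(CC=C(C)C)c1O | intermediate
9 | 1-[2-hydroxy-4-(methoxymethoxy)-3-(3-methylbut-2-en-1-yl)phenyl]ethanone | CC(=O)c1ccc(OCOC)c(CC=C(C)C)c1O | intermediate
10 | 1-[2-methoxy-4-(methoxymethoxy)-3-(3-methylbut-2-en-1-yl)phenyl]ethanone | CC(=O)c1ccc(OCOC)c(CC=C(C)C)c1OC | intermediate
11 | N'-{1-[2-methoxy-4-(methoxymethoxy)-3-(3-methylbut-2-en-1-yl)phenyl]ethylidene}-2,4,6-tri(propan-2-yl)benzenesulfonohydrazide | CC(=NNS(=O)(=O)c1c(C(C)C)cc(C(C)C)cc1C(C)C)c1ccc(OCOC)c(CC=C(C)C)c1OC | intermediate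
12 | {1-[2-methoxy-4-(methoxymethoxy)-3-(3-methylbut-2-en-1-yl)phenyl]ethenyl}lithium (not isolated) | [Li]C(=C)c1ccc(OCOC)c(CC=C(C)C)c1OC | intermediate
13 | racemic 1-{4-methoxy-2-(methoxymethoxy)-6-[(2-methylbut-3-en-2-yl)oxy]phenyl}-2-[2-methoxy-4-(methoxymethoxy)-3-(3-methylbut-2-en-1-yl)phenyl]prop-2-en-1-ol | C=C(C(O)c1c(OCOC)cc(OC)cc1OC(C)(C)C=C)c1ccc(OCOC)c(CC=C(C)C)c1OC | intermediate
14 | 1-{4-methoxy-2-(methoxymethoxy)-6-[(2-methylbut-3-en-2-yl)oxy]phenyl}-2-[2-methoxy-4-(methoxymethoxy)-3-(3-methylbut-2-en-1-yl)phenyl]prop-2-en-1-one | C=C(C(=O)c1c(OCOC)cc(OC)cc1OC(C)(C)C=C)c1ccc(OCOC)c(CC=C(C)C)c1OC | intermediate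
15 | racemic 5-methoxy-3-(methoxymethoxy)-2-{2-[2-methoxy-4-(methoxymethoxy)-3-(3-methylbut-2-en-1-yl)phenyl]prop-2-enoyl}-6-(3-methylbut-2-en-1-yl)cyclohexa-2,4-dien-1-one (not isolated) | C=C(C(=O)C1=C(OCOC)C=C(OC)C(CC=C(C)C)C1=O)c1ccc(OCOC)c(CC=C(C)C)c1OC | intermediate
16 | 1-[2-hydroxy-4-methoxy-6-(methoxymethoxy)-3-(3-methylbut-2-en-1-yl)phenyl]-2-[2-methoxy-4-(methoxymethoxy)-3-(3-methylbut-2-en-1-yl)phenyl]prop-2-en-1-one (not isolated) | C=C(C(=O)c1c(OCOC)cc(OC)c(CC=C(C)C)c1O)c1ccc(OCOC)c(CC=C(C)C)c1OC | intermediate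
17 | racemic 7-methoxy-5-(methoxymethoxy)-3-[2-methoxy-4-(methoxymethoxy)-3-(3-methylbut-2-en-1-yl)phenyl]-8-(3-methylbut-2-en-1-yl)-2,3-dihydro-4H-chromen-4-one (not isolated) | COCOc1cc(OC)c(CC=C(C)C)c2OCC(c3ccc(OCOC)c(CC=C(C)C)c3OC)C(=O)c12 | intermediate
18 | potassium 7-methoxy-5-(methoxymethoxy)-3-[2-methoxy-4-(methoxymethoxy)-3-(3-methylbut-2-en-1-yl)phenyl]-8-(3-methylbut-2-en-1-yl)-2H-chromen-4-olate (not isolated) | [K+].[O-]C1=C(c2ccc(OCOC)c(CC=C(C)C)c2OC)COc2c(CC=C(C)C)c(OC)cc(OCOC)c12 | intermediate
19 | (3S)-3-hydroxy-7-methoxy-5-(methoxymethoxy)-3-[2-methoxy-4-(methoxymethoxy)-3-(3-methylbut-2-en-1-yl)phenyl]-8-(3-methylbut-2-en-1-yl)-2,3-dihydro-4H-chromen-4-one | COCOc1cc(OC)c(CC=C(C)C)c2OC[C@@](O)(c3ccc(OCOC)c(CC=C(C)C)c3OC)C(=O)c12 | intermediate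
20 | sophonorol F, (3S)-3,5-dihydroxy-3-[4-hydroxy-2-methoxy-3-(3-methylbut-2-en-1-yl)phenyl]-7-methoxy-8-(3-methylbut-2-en-1-yl)-2,3-dihydro-4H-chromen-4-one | COc1cc(O)c2c(c1CC=C(C)C)OC[C@@](O)(c1ccc(O)c(CC=C(C)C)c1OC)C2=O | target

## Step count and risks

Total step count: 12.
Longest linear sequence: 9 steps (from 5 through 6, 8, 9, 10, 11, 13, 14 and 19 to 20; steps 4 to 12).

Steps most likely to fail:

Step 11. The α-aryl enone may oligomerize (hetero-Diels–Alder dimerization, radical polymerization) at the temperature of the sigmatropic shift. The aryloxide may be lost reversibly from the enolate by β-elimination, and facial discrimination in the oxygen transfer to the crowded enolate may be poor. The fallback uncouples the events and sets the stereocentre with a catalyst instead of a stoichiometric reagent. It sets out from aldehyde 4, which is rearranged first (PhMe, 105 °C) by way of racemic 4-methoxy-2-(methoxymethoxy)-5-(3-methylbut-2-en-1-yl)-6-oxocyclohexa-1,3-diene-1-carbaldehyde F1 to 2-hydroxy-4-methoxy-6-(methoxymethoxy)-3-(3-methylbut-2-en-1-yl)benzaldehyde F2. Addition of vinyllithium 12 (2.2 equiv, THF, −78 °C, the first equivalent forming the phenoxide) should give racemic 1-[2-hydroxy-4-methoxy-6-(methoxymethoxy)-3-(3-methylbut-2-en-1-yl)phenyl]-2-[2-methoxy-4-(methoxymethoxy)-3-(3-methylbut-2-en-1-yl)phenyl]prop-2-en-1-ol F3. Oxidation with MnO2 (CH2Cl2, rt) should give phenol enone 16, which closes at room temperature by the same oxa-Michael addition (O1–C2) to racemic isoflavanone 17, now isolated, so the enone is never heated. Phase-transfer aerobic α-hydroxylation of 17 (O2, P(OEt)3, 50% aqueous KOH, PhMe, 0 °C, 10 mol% N-(9-anthracenylmethyl)cinchonidinium bromide or its cinchoninium pseudoenantiomer, whichever gives the (3S) sense) comes back to the route at 19.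

Step 2. The soft allylpalladium electrophile may allylate the electron-rich phloroglucinol-type ring at carbon, and reversible ionization of the product on palladium may isomerize the branched ether to the linear prenyl ether. The fallback sets out from 2 and replaces the allylpalladium chemistry by a hard propargylic electrophile. Copper-catalysed O-propargylation (3-chloro-3-methylbut-1-yne, CuCl2·2H2O cat., DBU, MeCN, 0 °C) should give 2-hydroxy-4-methoxy-6-[(2-methylbut-3-yn-2-yl)oxy]benzaldehyde F4. Semihydrogenation (H2, Pb-poisoned Pd/CaCO3, quinoline, EtOAc, rt) comes back to the route at 3.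

Step 9. Generation of the vinyllithium may be incomplete (protonation by the medium, competing directed ortho-lithiation next to the MOM ether), and the very electron-rich benzylic allylic alcohol may ionize on work-up. The fallback sets out from ketone 10 and avoids organolithium chemistry. Enol triflation (KN(SiMe3)2, PhNTf2, THF, −78 °C) should give 1-[2-methoxy-4-(methoxymethoxy)-3-(3-methylbut-2-en-1-yl)phenyl]ethenyl trifluoromethanesulfonate F5. Nozaki–Hiyama–Kishi coupling with aldehyde 4 (CrCl2, NiCl2 cat., DMF, rt) comes back to the route at 13.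

## Further compounds

F1 | step 11 | racemic 4-methoxy-2-(methoxymethoxy)-5-(3-methylbut-2-en-1-yl)-6-oxocyclohexa-1,3-diene-1-carbaldehyde | O=CC1=C(OCOC)C=C(OC)C(CC=C(C)C)C1=O
F2 | step 11 | 2-hydroxy-4-methoxy-6-(methoxymethoxy)-3-(3-methylbut-2-en-1-yl)benzaldehyde | COCOc1cc(OC)c(CC=C(C)C)c(O)c1C=O
F3 | step 11 | racemic 1-[2-hydroxy-4-methoxy-6-(methoxymethoxy)-3-(3-methylbut-2-en-1-yl)phenyl]-2-[2-methoxy-4-(methoxymethoxy)-3-(3-methylbut-2-en-1-yl)phenyl]prop-2-en-1-ol | C=C(C(O)c1c(OCOC)cc(OC)c(CC=C(C)C)c1O)c1ccc(OCOC)c(CC=C(C)C)c1OC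
F4 | step 2 | 2-hydroxy-4-methoxy-6-[(2-methylbut-3-yn-2-yl)oxy]benzaldehyde | COc1cc(O)c(C=O)c(OC(C)(C)C#C)c1
F5 | step 9 | 1-[2-methoxy-4-(methoxymethoxy)-3-(3-methylbut-2-en-1-yl)phenyl]ethenyl trifluoromethanesulfonate | C=C(OS(=O)(=O)C(F)(F)F)c1ccc(OCOC)c(CC=C(C)C)c1OC
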